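**Retrosynthetic overview**

1. Ring numbering: C1 (bears C7H2OH), C2 (C=O), C3 (O‑epoxyangelate), C4 (isopropyl), C5 (O‑angelate), C6 (=CH). The plan rests on reading ring carbons C1–C6, in this order, as C1–C6 of levoglucosenone: its C2 ketone is the ring ketone, its pyranose oxygen on C5 is the angelate oxygen O5 (already R), and its enone β‑carbon C4 takes the isopropyl group.
2. Late stage: both esters (Yamaguchi), the C1–C7 bond (Morita–Baylis–Hillman) and the C3–O bond (enolate hydroxylation anti to isopropyl) are removed to reach cyclohexenone 14.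
3. Key disconnection: the C1=C6 double bond of 14 is opened to dienone 13 (ring‑closing metathesis); this is the only step that forms the carbocycle.
4. 13 from levoglucosenone: Cu‑catalysed isopropyl addition anti to the 1,6‑anhydro bridge (sets C4), C2 reduced and later reoxidised, bridge hydrolysed, Wittig at C1, C5/C6 diol → epoxide → sulfonium‑ylide vinylation at C6, O5 as PMB ether.
5. Side chain: (2R,3R)‑epoxyangelic acid 22 from angelic acid by reduction, Sharpless epoxidation and oxidation; its oxirane is made before coupling.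

Key step: step 11

Remark (assumption): step 2 creates a C2 carbinol centre that step 10 turns back into the ketone. Both C2 epimers are carried together, so the SMILES of 4–12 leave this centre (and the anomeric centre of lactol 5) without a configuration. Sugar numbering C1–C6 equals the ring numbering throughout.

**Route**

Step 1
Reactants: 1 levoglucosenone; 2 isopropylmagnesium chloride
Product: 3 4‑isopropyl‑dihydrolevoglucosenone [(1S,2R,5R)‑2‑isopropyl‑6,8‑dioxabicyclo[3.2.1]octan‑4‑one; isopropyl anti to the C6–O6 bridge]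
Conditions: CuBr·SMe2 (10 mol%), THF, −78 → −40 °C; aq. NH4Cl
Reagents that add atoms: none
Why: Copper‑catalysed conjugate addition of the Grignard reagent to the enone; the 1,6‑anhydro bridge blocks one face of C4, so isopropyl should enter from the opposite face and set C4 (R), while C5 is untouched.

Step 2
Reactants: 3
Product: 4 1,6‑anhydro‑3,4‑dideoxy‑4‑C‑isopropyl‑β‑D‑hexopyranose (2‑isopropyl‑6,8‑dioxabicyclo[3.2.1]octan‑4‑ol; both C2 carbinol epimers)
Conditions: NaBH4, MeOH, 0 °C
Reagents that add atoms: none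
Why: Borohydride reduction of the ketone masks C2 as a carbinol for the base‑ and ylide‑mediated steps; its configuration is irrelevant because step 10 reoxidises it, and the bicyclic acetal is inert to hydride.

Step 3
Reactants: 4
Product: 5 3,4‑dideoxy‑4‑C‑isopropyl‑D‑hexopyranose (lactol; anomers and C2 epimers; isopropyl trans to the C5 CH2OH)
Conditions: Amberlyst 15 (H+ form), H2O–dioxane, 90 °C
Reagents that add atoms: water, O
Why: Acid‑catalysed hydrolysis of the strained bicyclic 1,6‑anhydro acetal (glycoside hydrolysis), favoured because the free pyranose can place isopropyl and CH2OH equatorial; C4 and C5 are not involved.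

Step 4
Reactants: 5
Product: 6 (2S,3R)‑3‑isopropylhept‑6‑ene‑1,2,5‑triol (C5 carbinol epimers; heptene C2/C3 are sugar C5/C4)
Conditions: Ph3PCH3Br (4.5 equiv), KOtBu (4.4 equiv), THF, 0 → 60 °C
Reagents that add atoms: methyltriphenylphosphonium bromide, C[P+](c1ccccc1)(c1ccccc1)c1ccccc1.[Br-]
Why: Wittig methylenation of the open‑chain aldehyde form of the lactol with excess ylide (three equivalents are used up by the hydroxyls) turns C1 into the vinyl CH and frees O5–H; any base‑induced epimerisation can only touch the temporary C2 centre.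

Step 5
Reactants: 6
Product: 8 (5R)‑6‑methyl‑5‑[(2S)‑oxiran‑2‑yl]hept‑1‑en‑3‑ol (C5–C6 epoxide; C3 carbinol epimers), via primary tosylate 7 (not isolated)
Conditions: TsCl (1.05 equiv), Et3N, Bu2SnO (2 mol%), CH2Cl2, 0 °C → rt; then K2CO3, MeOH, rt
Reagents that add atoms: none
Why: Stannylene‑acetal‑directed sulfonylation picks the primary hydroxyl of the 1,2‑diol, and intramolecular Williamson displacement (3‑exo‑tet) by O5 closes the epoxide with retention at C5, since only the C6–O bond is broken.

Step 6
Reactants: 8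
Product: 9 tert‑butyldimethylsilyl ether of 8 at the allylic (C2) hydroxyl
Conditions: TBSCl, imidazole, DMF, rt
Reagents that add atoms: tert‑butyldimethylsilyl chloride, CC(C)(C)[Si](C)(C)Cl
Why: Silyl ether formation on the only free hydroxyl marks O2 as distinct from O5 for steps 8–10; the epoxide tolerates imidazole.

Step 7
Reactants: 9
Product: 10 (3R,4R)‑6‑(tert‑butyldimethylsilyloxy)‑4‑isopropylocta‑1,7‑dien‑3‑ol (silyloxy carbon epimers)
Conditions: Me3SI (4 equiv), n‑BuLi (3.9 equiv), THF, −10 °C → rt; aq. NH4Cl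
Reagents that add atoms: trimethylsulfonium iodide, C[S+](C)C.[I-]
Why: Dimethylsulfonium methylide opens the epoxide at the unhindered terminal carbon C6, and a second equivalent of ylide eliminates dimethyl sulfide from the β‑alkoxy sulfonium salt (sulfonium‑ylide one‑carbon homologation of an epoxide to an allylic alcohol); the C5–O bond is never broken, so C5 keeps its configuration.

Step 8
Reactants: 10
Product: 11 tert‑butyl{[(5R,6R)‑5‑isopropyl‑6‑(4‑methoxybenzyloxy)octa‑1,7‑dien‑3‑yl]oxy}dimethylsilane (C3 epimers)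
Conditions: NaH, PMBCl, Bu4NI (cat.), DMF, 0 °C → rt
Reagents that add atoms: 4‑methoxybenzyl chloride, COc1ccc(CCl)cc1
Why: Williamson etherification of the sodium alkoxide at O5 with the benzylic chloride (iodide catalysis); the secondary TBS ether has no neighbouring alkoxide to migrate to.

Step 9
Reactants: 11
Product: 12 (5R,6R)‑5‑isopropyl‑6‑(4‑methoxybenzyloxy)octa‑1,7‑dien‑3‑ol (C3 epimers)
Conditions: Bu4NF, THF, rt
Reagents that add atoms: none
Why: Fluoride cleavage of the silyl ether frees only O2; the PMB ether and both terminal alkenes are inert.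

Step 10
Reactants: 12
Product: 13 (5R,6R)‑5‑isopropyl‑6‑(4‑methoxybenzyloxy)octa‑1,7‑dien‑3‑one
Conditions: Dess–Martin periodinane, CH2Cl2, 0 °C → rt
Reagents that add atoms: none
Why: Dess–Martin oxidation of the allylic alcohol gives the vinyl ketone under non‑basic conditions and merges both C2 epimers into one compound, which is used at once.

Step 11
Reactants: 13
Product: 14 (4R,5R)‑5‑isopropyl‑4‑(4‑methoxybenzyloxy)cyclohex‑2‑en‑1‑one (ether oxygen cis to isopropyl)
Conditions: second‑generation Hoveyda–Grubbs catalyst RuCl2(H2IMes)(=CH‑C6H4‑2‑OiPr) (5 mol%), CH2Cl2 (0.005 M), 40 °C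
Reagents that add atoms: none
Why: Ring‑closing olefin metathesis: the ruthenium alkylidene forms first on the more electron‑rich allylic‑ether vinyl group (C6), adds to the vinyl ketone terminus (C1) within the same molecule through a ruthenacyclobutane, and cycloreversion gives the C1=C6 ring alkene while ethylene is lost. The closest known reaction type is the ring‑closing metathesis of carbohydrate‑derived 1,7‑dien‑3‑ones to 4‑alkoxycyclohex‑2‑enones with NHC‑ligated ruthenium catalysts. The one ring is closed by joining the two internal alkene carbons of a 1,7‑diene, which for a six‑membered ring can only give the cis ring alkene. No stereocentre is formed; C4 and C5 are not α to the ketone and the conditions are neutral, so the configuration fixed by the bridge‑directed conjugate addition and by the sugar C5 should pass through unchanged. The selectivity needed is cyclisation over cross‑metathesis or oligomerisation of the vinyl ketone, which high dilution, the favourable six‑membered ring and the slow homodimerisation of electron‑poor vinyl ketones should secure.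

Step 12
Reactants: 14
Product: 15 2‑(hydroxymethyl)‑5‑isopropyl‑4‑(4‑methoxybenzyloxy)cyclohex‑2‑en‑1‑one (stereocentres as in 14)
Conditions: 37% aq. HCHO, DMAP (0.5 equiv), THF–H2O, rt
Reagents that add atoms: formaldehyde, C=O
Why: Morita–Baylis–Hillman reaction: reversible DMAP addition at C6 gives an enolate that adds to formaldehyde at C1, and loss of DMAP restores the enone with C7 in place; it is run here because no base‑sensitive ester is yet present.

Step 13
Reactants: 15
Product: 16 2‑(tert‑butyldimethylsilyloxymethyl)‑5‑isopropyl‑4‑(4‑methoxybenzyloxy)cyclohex‑2‑en‑1‑one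
Conditions: TBSCl, imidazole, CH2Cl2, 0 °C → rt
Reagents that add atoms: tert‑butyldimethylsilyl chloride, CC(C)(C)[Si](C)(C)Cl
Why: Silylation of the primary allylic hydroxyl keeps O7 out of the enolate and acylation steps that follow.

Step 14
Reactants: 16
Product: 18 6‑hydroxy derivative of 16 (ring C3–OH trans to isopropyl; C3 S, C4 S, C5 R in ring numbering), via potassium enolate 17 (not isolated)
Conditions: KN(SiMe3)2, THF, −78 °C; then 2‑(phenylsulfonyl)‑3‑phenyloxaziridine, −78 °C; aq. NH4Cl
Reagents that add atoms: 2‑(phenylsulfonyl)‑3‑phenyloxaziridine, O=S(=O)(c1ccccc1)N1OC1c1ccccc1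
Why: Kinetic α′‑deprotonation gives the cross‑conjugated enolate (as with carvone), and electrophilic hydroxylation by the N‑sulfonyloxaziridine should occur on the face opposite the adjacent isopropyl group (and the cis C5 ether), setting C3 trans to C4.

Step 15
Reactants: 19 angelic acid
Product: 20 (Z)‑2‑methylbut‑2‑en‑1‑ol
Conditions: LiAlH4, Et2O, 0 °C → rt
Reagents that add atoms: none
Why: Hydride reduction of the carboxylic acid to the allylic alcohol; the trisubstituted alkene is not reduced and keeps its Z geometry.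

Step 16
Reactants: 20
Product: 21 [(2S,3R)‑2,3‑dimethyloxiran‑2‑yl]methanol
Conditions: Ti(OiPr)4 (10 mol%), L‑(+)‑diethyl tartrate (12 mol%), t‑BuOOH, 4 Å molecular sieves, CH2Cl2, −20 °C
Reagents that add atoms: tert‑butyl hydroperoxide, CC(C)(C)OO
Why: Sharpless asymmetric epoxidation; the L‑(+)‑tartrate complex delivers oxygen to the alkene face that gives the (2S,3R) epoxy alcohol, and the Z geometry fixes the C3 methyl cis to CH2OH.

Step 17
Reactants: 21
Product: 22 (2R,3R)‑2,3‑dimethyloxirane‑2‑carboxylic acid (epoxyangelic acid)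
Conditions: RuCl3·xH2O (2 mol%), NaIO4, CCl4–MeCN–H2O, rt
Reagents that add atoms: sodium periodate, [Na+].[O-]I(=O)(=O)=O
Why: Ruthenium tetroxide oxidation (catalytic RuCl3 with NaIO4) of the primary alcohol to the acid leaves the epoxide and both centres untouched; the C2 descriptor changes from S to R only because CO2H outranks the ring carbon.

Step 18
Reactants: 18; 22
Product: 24 C3 (2R,3R)‑epoxyangelate of 18, via mixed anhydride 23 (not isolated)
Conditions: 22, 2,4,6‑trichlorobenzoyl chloride, Et3N, THF, rt; then 18, DMAP, toluene, rt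
Reagents that add atoms: none
Why: Yamaguchi esterification: the alcohol attacks the unhindered epoxy‑acyl carbonyl of the mixed anhydride, with retention at C3 because only the O–H bond is broken; any minor enantiomer of 22 would end up as a separable diastereomer.

Step 19
Reactants: 24
Product: 25 C5 alcohol (PMB removed; C3 epoxyangelate and O7 TBS ether kept)
Conditions: DDQ, CH2Cl2–pH 7 buffer, 0 °C → rt
Reagents that add atoms: none
Why: Oxidative cleavage of the electron‑rich 4‑methoxybenzyl ether by DDQ under buffered conditions, which should spare the TBS ether, the epoxy ester and the electron‑poor enone.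

Step 20
Reactants: 25; 19 angelic acid
Product: 27 C5 angelate, C3 epoxyangelate, O7 TBS ether, via mixed anhydride 26 (not isolated)
Conditions: 19, 2,4,6‑trichlorobenzoyl chloride, Et3N, toluene, rt; then 25, 80 °C
Reagents that add atoms: none
Why: Yamaguchi‑type acylation through the trichlorobenzoyl mixed anhydride run without DMAP, the usual way to make angelates with little Z→E isomerisation; the trans‑1,3 relation of O3 and O5 rules out acyl migration.

Step 21
Reactants: 27
Product: 28 target CNP0293054.1
Conditions: HF·pyridine, pyridine, THF, 0 °C → rt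
Reagents that add atoms: none
Why: Buffered fluoride desilylation frees the primary C7 hydroxyl under mildly acidic conditions, which should avoid base‑induced acyl migration or epimerisation at C3 and leave the electron‑poor epoxide intact.

**Compound list**

1 | levoglucosenone, (1S,5R)‑6,8‑dioxabicyclo[3.2.1]oct‑2‑en‑4‑one | O=C1C=C[C@H]2CO[C@@H]1O2 | starting material
2 | isopropylmagnesium chloride | CC(C)[Mg]Cl | starting material
3 | (1S,2R,5R)‑2‑isopropyl‑6,8‑dioxabicyclo[3.2.1]octan‑4‑one | O=C1C[C@H](C(C)C)[C@H]2CO[C@@H]1O2 | intermediate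
4 | 1,6‑anhydro‑3,4‑dideoxy‑4‑C‑isopropyl‑β‑D‑hexopyranose (C2 epimers) | OC1C[C@H](C(C)C)[C@H]2CO[C@@H]1O2 | intermediate
5 | 3,4‑dideoxy‑4‑C‑isopropyl‑D‑hexopyranose (anomers, C2 epimers) | OC[C@H]1OC(O)C(O)C[C@@H]1C(C)C | intermediate
6 | (2S,3R)‑3‑isopropylhept‑6‑ene‑1,2,5‑triol (C5 epimers) | C=CC(O)C[C@H](C(C)C)[C@H](O)CO | intermediate
7 | (2S,3R)‑2,5‑dihydroxy‑3‑isopropylhept‑6‑en‑1‑yl 4‑methylbenzenesulfonate | C=CC(O)C[C@H](C(C)C)[C@H](O)COS(=O)(=O)c1ccc(C)cc1 | intermediate
8 | (5R)‑6‑methyl‑5‑[(2S)‑oxiran‑2‑yl]hept‑1‑en‑3‑ol (C3 epimers) | C=CC(O)C[C@H](C(C)C)[C@H]1CO1 | intermediate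
9 | TBS ether of 8 | C=CC(O[Si](C)(C)C(C)(C)C)C[C@H](C(C)C)[C@H]1CO1 | intermediate
10 | (3R,4R)‑6‑(tert‑butyldimethylsilyloxy)‑4‑isopropylocta‑1,7‑dien‑3‑ol | C=CC(O[Si](C)(C)C(C)(C)C)C[C@H](C(C)C)[C@H](O)C=C | intermediate
11 | PMB ether of 10 at O5 | C=CC(O[Si](C)(C)C(C)(C)C)C[C@H](C(C)C)[C@H](OCc1ccc(OC)cc1)C=C | intermediate
12 | (5R,6R)‑5‑isopropyl‑6‑(4‑methoxybenzyloxy)octa‑1,7‑dien‑3‑ol (C3 epimers) | C=CC(O)C[C@H](C(C)C)[C@H](OCc1ccc(OC)cc1)C=C | intermediate
13 | (5R,6R)‑5‑isopropyl‑6‑(4‑methoxybenzyloxy)octa‑1,7‑dien‑3‑one | C=C[C@@H](OCc1ccc(OC)cc1)[C@@H](C(C)C)CC(=O)C=C | intermediate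
14 | (4R,5R)‑5‑isopropyl‑4‑(4‑methoxybenzyloxy)cyclohex‑2‑en‑1‑one | COc1ccc(CO[C@@H]2C=CC(=O)C[C@@H]2C(C)C)cc1 | intermediate
15 | 2‑(hydroxymethyl) derivative of 14 | COc1ccc(CO[C@@H]2C=C(CO)C(=O)C[C@@H]2C(C)C)cc1 | intermediate
16 | O7 TBS ether of 15 | COc1ccc(CO[C@@H]2C=C(CO[Si](C)(C)C(C)(C)C)C(=O)C[C@@H]2C(C)C)cc1 | intermediate
17 | potassium α′‑enolate of 16 | COc1ccc(CO[C@@H]2C=C(CO[Si](C)(C)C(C)(C)C)C(O[K])=C[C@@H]2C(C)C)cc1 | intermediate
18 | C3 alcohol (OH trans to isopropyl) | COc1ccc(CO[C@@H]2C=C(CO[Si](C)(C)C(C)(C)C)C(=O)[C@@H](O)[C@@H]2C(C)C)cc1 | intermediate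
19 | angelic acid, (Z)‑2‑methylbut‑2‑enoic acid | C/C=C(/C)C(=O)O | starting material
20 | (Z)‑2‑methylbut‑2‑en‑1‑ol | C/C=C(/C)CO | intermediate
21 | [(2S,3R)‑2,3‑dimethyloxiran‑2‑yl]methanol | OC[C@]1(C)O[C@@H]1C | intermediate
22 | (2R,3R)‑2,3‑dimethyloxirane‑2‑carboxylic acid | OC(=O)[C@]1(C)O[C@@H]1C | intermediate
23 | (2R,3R)‑epoxyangelic 2,4,6‑trichlorobenzoic anhydride | O=C(OC(=O)c1c(Cl)cc(Cl)cc1Cl)[C@]1(C)O[C@@H]1C | intermediate
24 | C3 epoxyangelate, C5 PMB ether, O7 TBS ether | COc1ccc(CO[C@@H]2C=C(CO[Si](C)(C)C(C)(C)C)C(=O)[C@@H](OC(=O)[C@]3(C)O[C@@H]3C)[C@@H]2C(C)C)cc1 | intermediate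
25 | C5 alcohol, C3 epoxyangelate, O7 TBS ether | O[C@@H]1C=C(CO[Si](C)(C)C(C)(C)C)C(=O)[C@@H](OC(=O)[C@]2(C)O[C@@H]2C)[C@@H]1C(C)C | intermediate
26 | angelic 2,4,6‑trichlorobenzoic anhydride | C/C=C(/C)C(=O)OC(=O)c1c(Cl)cc(Cl)cc1Cl | intermediate
27 | C5 angelate, C3 epoxyangelate, O7 TBS ether | C/C=C(/C)C(=O)O[C@@H]1C=C(CO[Si](C)(C)C(C)(C)C)C(=O)[C@@H](OC(=O)[C@]2(C)O[C@@H]2C)[C@@H]1C(C)C | intermediate
28 | CNP0293054.1 (ring C3 S, C4 R, C5 R; oxirane 2R,3R; Z angelate) | C/C=C(/C)C(=O)O[C@@H]1C=C(CO)C(=O)[C@@H](OC(=O)[C@]2(C)O[C@@H]2C)[C@@H]1C(C)C | target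

**Step count and risks**

Total: 21 steps. Longest linear sequence: 18 steps (steps 1–14 and 18–21 from levoglucosenone); the epoxy acid branch is steps 15–17.

Steps most likely to fail:

- Step 11 (key ring closure). The vinyl ketone may undergo intermolecular cross‑metathesis or oligomerise, and the enone may chelate and deactivate the catalyst, so that ring closure stays incomplete. Fallback: set out from 12 and close the ring at the allylic‑alcohol oxidation level with the second‑generation Grubbs catalyst RuCl2(=CHPh)(H2IMes)(PCy3) in dilute CH2Cl2. This would give 5‑isopropyl‑4‑(4‑methoxybenzyloxy)cyclohex‑2‑en‑1‑ol F1. Oxidation of its allylic alcohol with MnO2 in CH2Cl2 comes back to the route at 14.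

- Step 12 (hydroxymethylation). Amine addition at C6, which is flanked by the C5 ether, may be slow or reversible, so that the reaction stalls or the product condenses further with formaldehyde. Fallback: from 14, α‑iodination through pyridine addition–elimination (I2, pyridine, CH2Cl2) would give the α‑iodo enone 2‑iodo‑5‑isopropyl‑4‑(4‑methoxybenzyloxy)cyclohex‑2‑en‑1‑one F2 (stereocentres as in 14). Stille coupling with (tributylstannyl)methanol [Pd(PPh3)4, zerovalent palladium, dioxane, 80 °C] comes back at 15.

- Step 20 (angeloylation). The angeloyl unit may isomerise to the E (tigloyl) isomer during activation, acylation of the hindered C5 hydroxyl may be slow, and the γ‑hydroxy enone may isomerise under base and heat. Fallback: from 25, acylate O5 at 0 °C with 2‑(diphenoxyphosphoryl)propanoic acid (DCC, DMAP cat., CH2Cl2) to give the O5 2‑(diphenoxyphosphoryl)propanoate of 25 F3. The Z alkene is then built on the ester by the Z‑selective diaryl phosphonate variant of the Horner–Wadsworth–Emmons reaction with acetaldehyde (NaI, DBU, THF, −78 → 0 °C), which comes back at 27.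

**Further compounds**

F1 | step 11 | 5‑isopropyl‑4‑(4‑methoxybenzyloxy)cyclohex‑2‑en‑1‑ol (C1 carbinol epimers; C4 and C5 as in 14) | COc1ccc(CO[C@@H]2C=CC(O)C[C@@H]2C(C)C)cc1
F2 | step 12 | 2‑iodo‑5‑isopropyl‑4‑(4‑methoxybenzyloxy)cyclohex‑2‑en‑1‑one | COc1ccc(CO[C@@H]2C=C(I)C(=O)C[C@@H]2C(C)C)cc1
F3 | step 20 | O5 2‑(diphenoxyphosphoryl)propanoate of 25 | CC(C(=O)O[C@@H]1C=C(CO[Si](C)(C)C(C)(C)C)C(=O)[C@@H](OC(=O)[C@]2(C)O[C@@H]2C)[C@@H]1C(C)C)P(=O)(Oc1ccccc1)Oc1ccccc1
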